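## Structural features

The target is a diaryl ether of two benzoic acids; it has no stereocentre, so no stereochemical relationship has to be set or preserved. Ring A is pentasubstituted: CO2H on C1, the ether oxygen on C2, a free OH on C3, Cl on C4, OMe on C5 and hydrogen only on C6. Ring B is a 2,6-dioxygenated 4-methylbenzoic acid, with CO2H on C1, the ether oxygen on C2, CH3 on C4 and OH on C6. The bridging oxygen joins ring A C2 (flanked by CO2H and OH) to ring B C2 (flanked by CO2H), so the ether is ortho-substituted on three sides and is a poor candidate for an aryl–oxygen coupling. Fragile points are the ring B acid (a 2-aryloxy-6-hydroxybenzoic acid, prone to decarboxylation in hot acid), the aryl chloride (lost under hydrogenolysis) and two electron-rich rings that over-halogenate easily. The real difficulty lies in the contiguous O, O, Cl, O array on ring A C2 to C5: the two ring A oxygens must be differentiated (OH on C3, OMe on C5) and the chlorine must go between them. The key step exploits the 1,3 relation of the oxygens on ring A C3 and C5 together with the carboxyl on C1 beside the aryloxy carbon C2. This pattern is that of a 7-aryloxy-2,4,6-trioxoheptanoate chain, whose C7 to C2 aldol closure makes the ring A C1–C2 bond.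

## Logic of the disconnections

**14 ⇒ 13.** The ring A carboxyl is traced back to its methyl ester (acyl–OCH3 bond). The ester is formed in the ring-building step and is the only group that needs aqueous base, so its hydrolysis is placed last. This leaves a single clean saponification to reach the diacid. The forward step must spare the aryl chloride and avoid decarboxylation of the ring B acid, hence mild temperature and cold acidification.

**13 ⇒ 12.** The ring B O–CH2Ph bond and the ring B ester O–C(CH3)3 bond are cut together. Both fall to one Lewis acid by alkyl–oxygen fission, so hydrogenolysis, which would endanger the C4–Cl bond, is avoided. Ring B then travels as a non-acidic, non-nucleophilic unit. The forward step must leave the C5 methyl ether and the ring A methyl ester untouched, which calls for low temperature and a cation scavenger.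

**12 ⇒ 11.** The ring A C4–Cl bond is cut. In 11 the only free hydroxyl is on C3, and its single open ortho position is C4, so a hydroxyl-directed chlorination is steered to the correct carbon. All earlier intermediates are then halogen-free. The forward step must make directed delivery win over undirected attack at C6 and on ring B.

**11 ⇒ 10.** The C5 O–CH3 bond is cut. Both ring A hydroxyls arise together in the ring-forming step; the one on C5 has hydrogen on both sides, whereas the one on C3 sits next to the bulky aryloxy group. The gain is a resorcinol that the aldol delivers directly. The forward step must be a monomethylation under steric control with limiting reagent.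

**10 ⇒ 8 (through 9).** The ring A C1–C2 bond is cut, which is the bond between chain C2 and chain C7. This opens ring A into a linear triketo ester in which ester, aryloxy group and both ring oxygens are already in place. The crowded diaryl ether oxygen becomes an ordinary alkyl aryl ether oxygen. The forward step must favour carbon cyclisation over oxygen cyclisation and must not touch the ring B ester.

**8 ⇒ 5 + 6 (through 7).** The chain C5–C6 bond is cut. This divides the chain into a purchasable C1–C5 diketo ester and a C6–C7 aryloxyacetyl donor. The donor is used as an N-methoxy-N-methyl amide so that the adduct stays as a chelate until work-up. The forward step requires the dianion 7 to react at its terminal carbon and not to destroy itself at its own keto ester.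

**5 ⇒ 3 + 4.** The ring B O–CH2 bond is cut. The ether oxygen is thus attached by SN2 displacement on an α-chloro amide and not by aryl–oxygen coupling. The forward step must alkylate a hydrogen-bonded phenol, which calls for Cs2CO3 and iodide catalysis.

**3 ⇒ 2.** The O–benzyl bond is cut. This leads back to a symmetrical diphenol. After the first alkylation the remaining hydroxyl is locked in a hydrogen bond to the ester carbonyl, so monobenzylation should stop cleanly. The forward step needs limiting benzyl bromide.

**2 ⇒ 1.** The ester O–C(CH3)3 bond is cut. A hindered, non-electrophilic ester is needed for the key step, and it is made by O-alkylation of the carboxylate, so the two ortho substituents do not hinder its formation. The forward step must run without heat or strong acid to avoid decarboxylation of 1.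

## Other disconnections considered

**Alternative 1:** The cut removes ring B bonds C1–C2 and C3–C4. In the forward step the ring A aryl ethynyl ether A3 would add to the electron-poor pyranone A2 in an inverse-demand Diels–Alder reaction. The oxygen-bearing alkyne carbon should bond to pyranone C3 and the terminal carbon to pyranone C6, and the bridged lactone then loses CO2 to give benzoate A1.
- In its favour: it is convergent, and the polarity of both partners agrees with the required regiochemistry. The chlorine and the OH/OMe differentiation of ring A are fixed on the simple phenol A4 before the rings are joined, so no late chlorination of a diaryl ether is needed. On this point it is better than the chosen plan.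
- Against it: A3 has to be made from the hindered phenol A4 by a dichlorovinyl ether and strong-base sequence beside an aryl chloride. The 4-methoxy group of A2 weakens the inverse demand, so heat would be needed for a heat- and acid-sensitive ynol ether. After the key step the ring B methyl ether must be cleaved beside the ring A methyl ether, a methyl ester flanked on both sides must be hydrolysed, and the acetal must be unmasked and oxidised.
- Comparison: on structure the two plans are equal, since neither needs an aryl–oxygen coupling and neither has stereochemistry. On mechanism the cycloaddition is as predictable as the aldol folding but needs harsher conditions. On step economy it is worse, because A4 needs its own multistep synthesis and the end game is longer.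

**Alternative 2:** The cut removes the ring B C5–C6 bond. In the forward step base would remove a proton from a terminal methyl group of the dienylidene malonate A6. The vinylogous carbanion would acylate on one malonate ester, and loss of methoxide and tautomerisation would give salicylate A5.
- In its favour: the ring B hydroxyl emerges free and in the right place, only one six-membered closure is possible, and the conditions are mild. As in alternative 1, the ring A chlorine is installed early on A4, which is better than the chosen plan on that point.
- Against it: A6 needs an addition–elimination of the hindered phenoxide of A4 onto a β-halo alkylidene malonate. The ring B ester of A5 is a di-ortho-substituted methyl ester whose hydrolysis competes with decarboxylation, whereas the chosen plan carries a tert-butyl ester removed by acid. An aldehyde oxidation beside free phenols remains.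
- Comparison: on mechanism it is the equal of the chosen plan, since both are carbanion-to-carbonyl closures that end in aromatisation. On structure it shifts the burden to the synthesis of A4. On step economy it is worse.

**Alternative 3:** The cut removes four ring A bonds (C1–C6, C3–C4, C5–C6, C2–C3). In the forward step irradiation of diazo ketone A8 would trigger a Wolff rearrangement to a vinylketene. This would add the silyl alkynyl ether A9 in a [2+2] reaction; the cyclobutenone opens, the dienylketene closes by 6π electrocyclisation, and tautomerisation gives phenol A7.
- In its favour: every position of ring A is programmed. The methoxy group arrives as such, the free hydroxyl comes from the ketene carbon, and the silyl group marks C4 for ipso-chlorination. It therefore avoids both the selective methylation and the directed chlorination of the chosen plan and is better on both points. The ring B building block is the same kind of alkylated orsellinate, which is equal.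
- Against it: A8 is a β-aryloxy acrylate carrying a diazoacetyl group and needs several steps and diazo handling. The key step is photochemical. An electron-poor, β-oxygenated vinylketene has other reaction channels. A9 is not an off-the-shelf reagent. Ipso-chlorodesilylation of an electron-rich ortho-silyl phenol competes with protodesilylation.
- Comparison: on mechanism it is a cascade of four pericyclic events, against one aldol closure in the chosen plan. On step economy it is estimated equal or slightly longer, with more delicate intermediates.

Key step: step 5

Remark on the chemistry: chain C2, C7, C6, C5, C4 and C3 of 8 become ring A C1 to C6 in that order, and no structure needed correction. Compound 8 is drawn as its triketo tautomer although enol forms should dominate. The two sp3 centres of 9 are left undefined because both are lost on aromatisation. The tert-butyl ester and benzyl ether are kept on ring B, with the benzyl ether removed by Lewis acid and not by hydrogenolysis because of the aryl chloride.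

## Route

Step 1
Reactants: 1 2,6-dihydroxy-4-methylbenzoic acid
Product: 2 tert-butyl 2,6-dihydroxy-4-methylbenzoate
Conditions: t-BuOC(=NH)CCl3 (2.5 equiv), THF/cyclohexane, rt
Reagents that add atoms: tert-butyl 2,2,2-trichloroacetimidate, CC(C)(C)OC(=N)C(Cl)(Cl)Cl
Why: Imidate esterification: the strongly acidic carboxyl protonates the imidate and the carboxylate oxygen captures the tert-butyl cation, so no attack on the di-ortho-hindered carbonyl carbon is needed. The hydrogen-bonded phenols should stay free without a Lewis acid, and room temperature avoids decarboxylation.

Step 2
Reactants: 2 tert-butyl 2,6-dihydroxy-4-methylbenzoate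
Product: 3 tert-butyl 2-(benzyloxy)-6-hydroxy-4-methylbenzoate
Conditions: BnBr (1.05 equiv), K2CO3 (1.1 equiv), acetone, 50 °C
Reagents that add atoms: benzyl bromide, BrCc1ccccc1
Why: Williamson ether synthesis on one of two equivalent phenols; after the first alkylation the remaining hydroxyl is tied into a six-membered hydrogen bond with the ester carbonyl and is much less nucleophilic, so the reaction should stop at the monoether.

Step 3
Reactants: 3 tert-butyl 2-(benzyloxy)-6-hydroxy-4-methylbenzoate; 4 2-chloro-N-methoxy-N-methylacetamide
Product: 5 tert-butyl 2-(benzyloxy)-6-{2-[methoxy(methyl)amino]-2-oxoethoxy}-4-methylbenzoate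
Conditions: Cs2CO3, NaI (cat.), DMF, 60 °C
Reagents that add atoms: none
Why: Williamson ether synthesis with Finkelstein activation: the cesium phenoxide breaks the chelate and displaces halide from the activated α-halo amide by SN2. The hindered tert-butyl ester and the N-methoxy-N-methyl amide are inert to carbonate.

Step 4
Reactants: 5 tert-butyl 2-(benzyloxy)-6-{2-[methoxy(methyl)amino]-2-oxoethoxy}-4-methylbenzoate; 6 methyl 2,4-dioxopentanoate
Product: 8 methyl 7-[3-(benzyloxy)-2-(tert-butoxycarbonyl)-5-methylphenoxy]-2,4,6-trioxoheptanoate, via dilithium dianion of methyl 2,4-dioxopentanoate 7 (not isolated)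
Conditions: 6 (1.5 equiv), LiN(i-Pr)2 (2.1 equiv per 6), THF, −78 → 0 °C; then 5, −78 → −20 °C; aq. NH4Cl, HCl to pH 4, 0 °C
Reagents that add atoms: none
Why: Claisen-type acylation of a 1,3-dicarbonyl dianion: the second deprotonation of 6 can only occur at the terminal methyl, and this most basic carbon of 7 adds to the N-methoxy-N-methyl amide. The lithium-chelated tetrahedral adduct should persist until the quench, which prevents over-addition and keeps the acidic triketone from consuming 7; a cold, mildly acidic work-up limits pyranone formation.

Step 5
Reactants: 8 methyl 7-[3-(benzyloxy)-2-(tert-butoxycarbonyl)-5-methylphenoxy]-2,4,6-trioxoheptanoate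
Product: 10 methyl 2-[3-(benzyloxy)-2-(tert-butoxycarbonyl)-5-methylphenoxy]-3,5-dihydroxybenzoate, via cyclic aldol carbinol 9 (not isolated)
Conditions: Mg(OMe)2 (4 equiv), MeOH, rt → 50 °C; then 1 M HCl, 0 °C
Reagents that add atoms: none
Why: Mg(OMe)2 should convert 8 into a chelated polyenolate in which the C2 ketone next to the ester remains the most electrophilic carbonyl and C7 is the only carbon whose attack gives a six-membered carbocycle. The C7 enolate, activated by the C6 ketone and the aryloxy group, adds to C2 in an intramolecular aldol reaction to give carbinol 9; the closure is 6-(enolendo)-exo-trig and is allowed by the ring-closure rules for enolates. Carbinol 9 then loses water by an E1cB pathway and the C4 and C6 carbonyls enolise, so that aromatisation to 10 makes the sequence irreversible. The closest known reaction type is the base-mediated aldol aromatisation of 2,4,6-trioxoheptanoates to 3,5-dihydroxybenzoates, applied here to a chain whose nucleophilic terminus bears an aryloxy group, as in aldol condensations of α-aryloxy ketones. No stereocentre survives, because the two sp3 centres of 9 both become aromatic carbons. Carbon cyclisation must win over oxygen cyclisation to a 4-pyranone; a basic, chelating medium favours C–C bond formation, and the acid work-up is kept cold and short. Attack of C7 on the ring B ester, a five-membered Dieckmann closure to a benzofuranone, should be suppressed by the tert-butyl group and the two ortho substituents of that ester. Methoxide in methanol makes exchange at the ring A ester degenerate, and magnesium chelation should hold back retro-Claisen cleavage at the α-keto ester.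

Step 6
Reactants: 10 methyl 2-[3-(benzyloxy)-2-(tert-butoxycarbonyl)-5-methylphenoxy]-3,5-dihydroxybenzoate
Product: 11 methyl 2-[3-(benzyloxy)-2-(tert-butoxycarbonyl)-5-methylphenoxy]-3-hydroxy-5-methoxybenzoate
Conditions: MeI (1.05 equiv), K2CO3 (1.05 equiv), acetone, 0 °C → rt
Reagents that add atoms: iodomethane, CI
Why: Williamson O-methylation under steric control: the C5 hydroxyl has hydrogen on both sides, whereas the C3 hydroxyl lies beside the twisted, di-ortho-substituted aryloxy group, so limiting base and iodomethane should alkylate C5 preferentially.

Step 7
Reactants: 11 methyl 2-[3-(benzyloxy)-2-(tert-butoxycarbonyl)-5-methylphenoxy]-3-hydroxy-5-methoxybenzoate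
Product: 12 methyl 2-[3-(benzyloxy)-2-(tert-butoxycarbonyl)-5-methylphenoxy]-4-chloro-3-hydroxy-5-methoxybenzoate
Conditions: SO2Cl2 (1.05 equiv), 2,2,6,6-tetramethylpiperidine (10 mol%), toluene, 0 °C → rt
Reagents that add atoms: sulfuryl chloride, O=S(=O)(Cl)Cl
Why: Amine-catalysed ortho-selective chlorination of a phenol: the hindered amine is converted into an N-chloro species that hydrogen-bonds to the phenolic hydroxyl and delivers chlorine to the adjacent carbon. The only free hydroxyl of 11 is on C3, and its ortho positions are C2 (occupied) and C4, so chlorine should enter C4 and not C6 or the hydroxyl-free ring B.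

Step 8
Reactants: 12 methyl 2-[3-(benzyloxy)-2-(tert-butoxycarbonyl)-5-methylphenoxy]-4-chloro-3-hydroxy-5-methoxybenzoate
Product: 13 2-[3-chloro-2-hydroxy-4-methoxy-6-(methoxycarbonyl)phenoxy]-6-hydroxy-4-methylbenzoic acid
Conditions: BCl3 (4 equiv), C6HMe5 (3 equiv), CH2Cl2, −78 → 0 °C; then H2O
Reagents that add atoms: none
Why: Lewis acid dealkylation by alkyl–oxygen fission: BCl3 cleaves the benzyl ether, with pentamethylbenzene trapping the benzyl cation by Friedel–Crafts alkylation, and ionises the tert-butyl ester. The C5 methyl ether, which has no chelating carbonyl beside it, the methyl ester and the aryl chloride should survive at or below 0 °C.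

Step 9
Reactants: 13 2-[3-chloro-2-hydroxy-4-methoxy-6-(methoxycarbonyl)phenoxy]-6-hydroxy-4-methylbenzoic acid
Product: 14 2-(6-carboxy-3-chloro-2-hydroxy-4-methoxyphenoxy)-6-hydroxy-4-methylbenzoic acid
Conditions: LiOH·H2O (6 equiv), THF/H2O, rt → 40 °C; then 1 M HCl, 0 °C
Reagents that add atoms: lithium hydroxide, [Li+].[OH-]
Why: Saponification of the ring A methyl ester by acyl–oxygen cleavage; the ester has only one ortho substituent, and the electron-rich phenoxide rings protect the aryl chloride from substitution. Cold acidification should release the diacid without decarboxylation of the ring B acid.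

## Compound list

1 | 2,6-dihydroxy-4-methylbenzoic acid | Cc1cc(O)c(C(=O)O)c(O)c1 | starting material
2 | tert-butyl 2,6-dihydroxy-4-methylbenzoate | Cc1cc(O)c(C(=O)OC(C)(C)C)c(O)c1 | intermediate
3 | tert-butyl 2-(benzyloxy)-6-hydroxy-4-methylbenzoate | Cc1cc(O)c(C(=O)OC(C)(C)C)c(OCc2ccccc2)c1 | intermediate
4 | 2-chloro-N-methoxy-N-methylacetamide | CON(C)C(=O)CCl | starting material
5 | tert-butyl 2-(benzyloxy)-6-{2-[methoxy(methyl)amino]-2-oxoethoxy}-4-methylbenzoate | CON(C)C(=O)COc1cc(C)cc(OCc2ccccc2)c1C(=O)OC(C)(C)C | intermediate
6 | methyl 2,4-dioxopentanoate | CC(=O)CC(=O)C(=O)OC | starting material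
7 | dilithium dianion of methyl 2,4-dioxopentanoate (not isolated) | [Li+].[Li+].COC(=O)C([O-])=CC([O-])=C | intermediate
8 | methyl 7-[3-(benzyloxy)-2-(tert-butoxycarbonyl)-5-methylphenoxy]-2,4,6-trioxoheptanoate | COC(=O)C(=O)CC(=O)CC(=O)COc1cc(C)cc(OCc2ccccc2)c1C(=O)OC(C)(C)C | intermediate
9 | methyl 2-[3-(benzyloxy)-2-(tert-butoxycarbonyl)-5-methylphenoxy]-1-hydroxy-3,5-dioxocyclohexane-1-carboxylate (cyclic aldol carbinol, not isolated, configuration undefined) | COC(=O)C1(O)CC(=O)CC(=O)C1Oc1cc(C)cc(OCc2ccccc2)c1C(=O)OC(C)(C)C | intermediate
10 | methyl 2-[3-(benzyloxy)-2-(tert-butoxycarbonyl)-5-methylphenoxy]-3,5-dihydroxybenzoate | COC(=O)c1cc(O)cc(O)c1Oc1cc(C)cc(OCc2ccccc2)c1C(=O)OC(C)(C)C | intermediate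
11 | methyl 2-[3-(benzyloxy)-2-(tert-butoxycarbonyl)-5-methylphenoxy]-3-hydroxy-5-methoxybenzoate | COC(=O)c1cc(OC)cc(O)c1Oc1cc(C)cc(OCc2ccccc2)c1C(=O)OC(C)(C)C | intermediate
12 | methyl 2-[3-(benzyloxy)-2-(tert-butoxycarbonyl)-5-methylphenoxy]-4-chloro-3-hydroxy-5-methoxybenzoate | COC(=O)c1cc(OC)c(Cl)c(O)c1Oc1cc(C)cc(OCc2ccccc2)c1C(=O)OC(C)(C)C | intermediate
13 | 2-[3-chloro-2-hydroxy-4-methoxy-6-(methoxycarbonyl)phenoxy]-6-hydroxy-4-methylbenzoic acid | COC(=O)c1cc(OC)c(Cl)c(O)c1Oc1cc(C)cc(O)c1C(=O)O | intermediate
14 | 2-(6-carboxy-3-chloro-2-hydroxy-4-methoxyphenoxy)-6-hydroxy-4-methylbenzoic acid (CNP0310398.0) | COc1cc(C(=O)O)c(Oc2cc(C)cc(O)c2C(=O)O)c(O)c1Cl | target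

## Step count and least certain steps

Total step count: 9. Longest linear sequence: 9 steps (1 to 14); 4 and 6 enter as purchased materials.

**Step 5 (key step).** The most likely failures are diversion of the triketo ester into oxygen cyclisation (pyranone formation), methoxide-induced retro-Claisen cleavage at the α-keto ester, or sluggish attack of the hindered secondary α-aryloxy carbanion. Fallback: make the diaryl ether by copper-catalysed coupling instead of ring construction, setting out from 3 and returning at 10.
- Commercial methyl 3,5-dihydroxybenzoate would be brominated with N-bromosuccinimide to methyl 2-bromo-3,5-dihydroxybenzoate F1.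
- F1 would be allylated (allyl bromide, K2CO3) to methyl 2-bromo-3,5-bis(prop-2-en-1-yloxy)benzoate F2.
- Ullmann coupling of 3 with F2 (CuI, monovalent copper, with N,N-dimethylglycine and Cs2CO3 in dioxane at 100 °C, aided by the ortho ester of the bromide) should give methyl 2-[3-(benzyloxy)-2-(tert-butoxycarbonyl)-5-methylphenoxy]-3,5-bis(prop-2-en-1-yloxy)benzoate F3.
- Deallylation with Pd(PPh3)4 (zerovalent palladium) and morpholine would then give 10.

**Step 7.** The most likely failure is that undirected electrophilic chlorination outruns the hydroxyl-directed delivery. That would mean substitution para to the C3 hydroxyl (at C6), substitution on the electron-rich ring B, or over-chlorination. Fallback: a chelation-directed C–H chlorination, setting out from 11 and returning at 12.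
- The C3 hydroxyl would be arylated with 2-fluoropyridine (Cs2CO3, DMSO, 100 °C) to methyl 2-[3-(benzyloxy)-2-(tert-butoxycarbonyl)-5-methylphenoxy]-5-methoxy-3-(pyridin-2-yloxy)benzoate F4.
- Pyridine-directed ortho-palladation with Pd(OAc)2 (divalent palladium) and N-chlorosuccinimide can only reach C4 and should give methyl 2-[3-(benzyloxy)-2-(tert-butoxycarbonyl)-5-methylphenoxy]-4-chloro-5-methoxy-3-(pyridin-2-yloxy)benzoate F5.
- N-Methylation with methyl triflate followed by NaOMe in methanol would remove the pyridyl group and give 12.

**Step 6.** The most likely failure is insufficient discrimination between the two ring A hydroxyls, giving methylation at C3 and double methylation, because their acidities are close and only sterics separate them. Fallback: reverse the order of events, setting out from 10 and returning at 12.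
- Amine-catalysed chlorination of 10 with SO2Cl2 at C4, the carbon ortho to both hydroxyls, should give methyl 2-[3-(benzyloxy)-2-(tert-butoxycarbonyl)-5-methylphenoxy]-4-chloro-3,5-dihydroxybenzoate F6.
- In F6 the C3 hydroxyl is flanked on both sides (Cl and aryloxy) and the C5 hydroxyl on one side only, so methylation with MeI and K2CO3 should then be far more selective for C5 and give 12.

**Step 4.** The most likely failure is self-condensation or decomposition of the dianion at its own α-keto ester, or proton transfer from the α-aryloxy methylene of 5 instead of acylation. Fallback: build the chain in the opposite sense, setting out from 5 and returning at 8.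
- The lithium enolate of acetone would be acylated by 5 to give tert-butyl 2-(benzyloxy)-6-[(2,4-dioxopentyl)oxy]-4-methylbenzoate F7.
- The dianion of F7, formed with LiN(i-Pr)2 at the terminal methyl, would be acylated with dimethyl oxalate to give 8. This is the standard acylation of a β-diketone dianion by an oxalate ester.

## Further compounds

F1 | step 5 | methyl 2-bromo-3,5-dihydroxybenzoate | COC(=O)c1cc(O)cc(O)c1Br
F2 | step 5 | methyl 2-bromo-3,5-bis(prop-2-en-1-yloxy)benzoate | COC(=O)c1cc(OCC=C)cc(OCC=C)c1Br
F3 | step 5 | methyl 2-[3-(benzyloxy)-2-(tert-butoxycarbonyl)-5-methylphenoxy]-3,5-bis(prop-2-en-1-yloxy)benzoate | COC(=O)c1cc(OCC=C)cc(OCC=C)c1Oc1cc(C)cc(OCc2ccccc2)c1C(=O)OC(C)(C)C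
F4 | step 7 | methyl 2-[3-(benzyloxy)-2-(tert-butoxycarbonyl)-5-methylphenoxy]-5-methoxy-3-(pyridin-2-yloxy)benzoate | COC(=O)c1cc(OC)cc(Oc2ccccn2)c1Oc1cc(C)cc(OCc2ccccc2)c1C(=O)OC(C)(C)C
F5 | step 7 | methyl 2-[3-(benzyloxy)-2-(tert-butoxycarbonyl)-5-methylphenoxy]-4-chloro-5-methoxy-3-(pyridin-2-yloxy)benzoate | COC(=O)c1cc(OC)c(Cl)c(Oc2ccccn2)c1Oc1cc(C)cc(OCc2ccccc2)c1C(=O)OC(C)(C)C
F6 | step 6 | methyl 2-[3-(benzyloxy)-2-(tert-butoxycarbonyl)-5-methylphenoxy]-4-chloro-3,5-dihydroxybenzoate | COC(=O)c1cc(O)c(Cl)c(O)c1Oc1cc(C)cc(OCc2ccccc2)c1C(=O)OC(C)(C)C
F7 | step 4 | tert-butyl 2-(benzyloxy)-6-[(2,4-dioxopentyl)oxy]-4-methylbenzoate | CC(=O)CC(=O)COc1cc(C)cc(OCc2ccccc2)c1C(=O)OC(C)(C)C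
A1 | alternative 1 | methyl 2-[3-chloro-6-(1,3-dioxolan-2-yl)-4-methoxy-2-(methoxymethoxy)phenoxy]-6-methoxy-4-methylbenzoate | COc1cc(C2OCCO2)c(Oc2cc(C)cc(OC)c2C(=O)OC)c(OCOC)c1Cl
A2 | alternative 1 | methyl 4-methoxy-6-methyl-2-oxo-2H-pyran-3-carboxylate | COC(=O)C1=C(OC)C=C(C)OC1=O
A3 | alternative 1 | 2-[4-chloro-2-(ethynyloxy)-5-methoxy-3-(methoxymethoxy)phenyl]-1,3-dioxolane | COc1cc(C2OCCO2)c(OC#C)c(OCOC)c1Cl
A4 | alternative 1 | 3-chloro-6-(1,3-dioxolan-2-yl)-4-methoxy-2-(methoxymethoxy)phenol | COc1cc(C2OCCO2)c(O)c(OCOC)c1Cl
A5 | alternative 2 | methyl 2-[3-chloro-6-(1,3-dioxolan-2-yl)-4-methoxy-2-(methoxymethoxy)phenoxy]-6-hydroxy-4-methylbenzoate | COC(=O)c1c(O)cc(C)cc1Oc1c(C2OCCO2)cc(OC)c(Cl)c1OCOC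
A6 | alternative 2 | dimethyl 2-{1-[3-chloro-6-(1,3-dioxolan-2-yl)-4-methoxy-2-(methoxymethoxy)phenoxy]-3-methylbut-2-en-1-ylidene}propanedioate | COC(=O)C(C(=O)OC)=C(C=C(C)C)Oc1c(C2OCCO2)cc(OC)c(Cl)c1OCOC
A7 | alternative 3 | methyl 2-[3-(benzyloxy)-2-(methoxycarbonyl)-5-methylphenoxy]-3-hydroxy-5-methoxy-4-(trimethylsilyl)benzoate | COC(=O)c1cc(OC)c([Si](C)(C)C)c(O)c1Oc1cc(C)cc(OCc2ccccc2)c1C(=O)OC
A8 | alternative 3 | methyl 2-(benzyloxy)-6-{[2-(2-diazoacetyl)-3-methoxy-3-oxoprop-1-en-1-yl]oxy}-4-methylbenzoate | COC(=O)C(=COc1cc(C)cc(OCc2ccccc2)c1C(=O)OC)C(=O)C=[N+]=[N-]
A9 | alternative 3 | (methoxyethynyl)trimethylsilane | COC#C[Si](C)(C)C
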